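**Remark (convention).** Germacrane numbering is used for every compound, including the six-membered precursors: ring C1–C10, lactone carbons C11–C13, C14 on C10, C15 on C4; α/β as usual for germacranolides (H-7 is α). The target is then 8β-angeloyloxy-1β,10α-epoxy-15-hydroxy-3-oxo-4αH-germacr-11(13)-en-6α,12-olide, (1R,4S,6R,7S,8R,10R).

**Remark (assumption).** The facial sense of the Rh/(S)-BINAP addition in step 1 is taken by analogy with cyclohexenone; should it be opposite, (R)-BINAP is used and nothing else changes.

## The problem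

Argophyllone B is a ten-membered carbocycle carrying a trans-fused α-methylene-γ-lactone (C6/C7), a trisubstituted trans-epoxide (C1/C10), a ketone (C3) and six stereocenters. The ring has to be formed with an (E)-C1=C10 olefin inside it, which penalises every end-to-end cyclisation. C6, C7 and C8 form a contiguous triad in which C8 can control C6 (1,3) and the ring conformation can control C7. C4 lies 1,4 to that triad across the ring and needs control of its own. The epoxide face can only be set by the conformation of the finished macrocycle. The C3 ketone is flanked by a β-hydroxymethyl group (retro-aldol, dehydration, epimerisation at C4) and a β,γ-epoxide (base opens it to a γ-hydroxy enone). The methylene lactone is a Michael acceptor and the angelate isomerises to the tiglate, so strong base and nucleophiles are excluded late. The feature that the plan exploits is twofold: the C6 oxygen is 1,5-related to the C1–C10 epoxide through C7–C8–C9 (the retron C6(=O)–C7–C8–C9–C10=C1 of a [3,3] shift), and C1–C6 together with C9/C10/C14 on C1 and C15 on C4 form a 2,5-dioxygenated p-menthane. The ten-membered ring is therefore the two-atom-per-side ring expansion of a cyclohexane C1–C6 bearing an isopropenyl group on C1 and an alkenyl carbinol at C6.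

## Retrosynthesis

**34 ⇒ 33.** The epoxide C1–O–C10 is cut last. The precursor 33 is the 1(10)-(E)-olefin with every other group in place, so the forward step is one neutral oxygen transfer to the only electron-rich alkene. It needs attack on the outer face of the (E)-cyclodecene.

**33 ⇒ 29.** The C3 ketone and the free C15 hydroxyl are traced to the 3β,15-acetonide 29 through diol 30, silyl ether 31 and ketone 32. Carrying C3 as a carbinol keeps the β-hydroxy ketone and the β,γ-unsaturated ketone out of all basic steps. The C3 carbinol is also the relay stereocenter used earlier.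

**29 ⇒ 26 + 27.** The C8–O ester bond is cut to alcohol 26 and angelic acid 27. A mixed-anhydride acylation is required that does not isomerise the (Z)-enoate.

**26 ⇒ 23 ⇒ 21 ⇒ 20.** C11=C13 is removed (Mannich/elimination on lactone 23). The lactone C12–O6 bond and the C6 carbinol are traced to β-hydroxy ketone 21 and its PMB ether 20. A hydroxyl-directed reduction lets C8 set C6 (1,3-anti), which does not depend on the ring conformation.

**20 ⇒ 16 + 17 (key).** Two bonds are cut: C7–C11 (enolate alkylation with bromoacetate 17) and C8–C9 (retro-oxy-Cope), with C1–C6 re-formed. This is preferred over cutting C6–C7 or C1=C10 of the open chain because the precursor 16 is a cyclohexanol with two alkenyl groups, and the forward step needs no dilution. The forward step must deliver four things at once: the ring, the (E)-olefin, C8 (from the (Z)-enol ether geometry) and a regiodefined C6–C7 enolate that is alkylated at C7 on its outer face.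

**16 ⇒ 9 + 14.** The C6–C7 bond is cut to ketone 9 and (Z)-2-bromovinyl PMB ether 14 (via vinyllithium 15). Addition anti to the isopropenyl group gives the trans-dialkenyl arrangement the chair transition state needs.

**9 ⇒ 7 ⇒ 5 ⇒ 4 ⇒ 3 ⇒ 1 + 2.** C4–C15 is cut by a silicon-tethered radical cyclisation (5 → 6 → 7), which places C15 cis to O3. O3 is set cis to the C1 isopropenyl group by 1,2-reduction of enone 3 (→ 4). C1 is set by a catalytic asymmetric conjugate addition of isopropenyl borate 2 to quinone monoketal 1. One catalyst-set stereocenter is thus relayed C1 → C3 → C4 → (C6) → C8 → C7 → C6 → C1/C10. The ketal in 1 is the latent C6 ketone (released from 8).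

**14 ⇒ 12 ⇒ 10 + 11.** The enol ether is made from 4-methoxybenzyl alcohol 10 by transfer vinylation with 11 (→ 12), then bromination/dehydrobromination (13 → 14).

## Roads not taken

**Alternative 1:** (the obvious one) cut C6–C7 and close the ring by an intramolecular Nozaki–Hiyama–Kishi or Barbier allylation of the open-chain aldehyde (Z)-2-(bromomethyl)enoate A1, giving the methylene lactone A2 directly. The forward step forms the lactone with its methylene in place. However, A1 needs C3, C4, C8 and the (E)-trisubstituted olefin to be built one by one in a long linear chain with no relay between them. The ring closure is a high-dilution macrocyclisation to a strained (E)-cyclodecene, and the required 6,7-trans/7,8-cis triad is not the inherent preference of a ten-membered allylation. The chosen plan forms the ring from a six-membered ring with the olefin geometry fixed by the mechanism.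

**Alternative 2:** cut C1=C10 and close by ring-closing metathesis of diene A3 to the same macrocycle A2. A trisubstituted olefin in a ten-membered ring is a poor metathesis target: ring strain favours oligomers, and where closure occurs the (Z)-isomer is expected, while the target needs (E). The [3,3] shift gives (E) from the chair transition state.

**Alternative 3:** cut C6–C10 in a Wharton–Grob sense: the hydroazulene hydroxy tosylate A4 would fragment to cyclodecenone A5 with the C6 ketone and the (E)-C1=C10 olefin. This is also a ring expansion, but A4 needs a quaternary C10 and two further stereocenters that are destroyed in the step. A5 has no oxygen at C8 and no regiodefined enolate, so C7 and C8 would have to be functionalised on the macrocycle without control. The oxy-Cope precursor is simpler and hands over C8–O and the C6–C7 enolate as part of the same event.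

Key step: step 9

## Route

**Step 1**
Reactants: 1 4,4-dimethoxycyclohexa-2,5-dien-1-one; 2 potassium trifluoro(prop-1-en-2-yl)borate
Product: 3 (S)-4,4-dimethoxy-5-(prop-1-en-2-yl)cyclohex-2-en-1-one
Conditions: [Rh(cod)2]BF4 (3 mol %), (S)-BINAP, Et3N, PhMe/H2O, 23 °C
Reagents that add atoms: none
Why: Rh(I)/BINAP-catalysed asymmetric 1,4-addition of an alkenyltrifluoroborate to a quinone monoketal; the ligand selects the enone face and sets C1 (S), and the two enone arms are equivalent so no regiochemical issue arises.

**Step 2**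
Reactants: 3
Product: 4 (1S,5S)-4,4-dimethoxy-5-(prop-1-en-2-yl)cyclohex-2-en-1-ol
Conditions: NaBH4, CeCl3·7H2O, MeOH, −78 → 0 °C
Reagents that add atoms: none
Why: Luche 1,2-reduction; hydride should add anti to the isopropenyl group (the carvone → cis-carveol pattern), giving the C3 carbinol cis to C1; this carbinol is the relay for C4.

**Step 3**
Reactants: 4
Product: 5 (bromomethyl)dimethylsilyl ether of 4
Conditions: BrCH2SiMe2Cl, Et3N, DMAP (cat.), CH2Cl2, 0 °C
Reagents that add atoms: (bromomethyl)chlorodimethylsilane, C[Si](C)(Cl)CBr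
Why: Plain silylation of a secondary allylic alcohol; it installs the tethered one-carbon radical precursor that becomes C15.

**Step 4**
Reactants: 5
Product: 7 (1S,2S,5S)-2-(hydroxymethyl)-4,4-dimethoxy-5-(prop-1-en-2-yl)cyclohexan-1-ol, via cyclic siloxane 6 (not isolated)
Conditions: Bu3SnH, AIBN (cat.), PhH, 80 °C, slow addition; then KF, KHCO3, 30% H2O2, THF/MeOH, 23 °C
Reagents that add atoms: hydrogen peroxide, OO
Why: Silicon-tethered 5-exo-trig radical cyclisation forms C4–C15 on the face of O3 (only the cis-fused oxasilolane can form), which sets C4 (S); Tamao oxidation then turns C–Si into C–OH. The isopropenyl group is out of reach of the tethered radical.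

**Step 5**
Reactants: 7
Product: 9 (4aS,7S,8aS)-2,2-dimethyl-7-(prop-1-en-2-yl)tetrahydro-4H-benzo[d][1,3]dioxin-6(5H)-one, via acetonide dimethyl ketal 8 (not isolated)
Conditions: 2-methoxypropene, PPTS (cat.), acetone, 0 °C; then H2O, 23 °C
Reagents that add atoms: 2-methoxypropene, COC(C)=C; water, O
Why: Kinetic acetonide formation on the cis-1,3-diol, then hydrolysis of the acyclic dimethyl ketal while acetone as solvent holds the acetonide; PPTS acidity is chosen to leave the α-isopropenyl stereocenter at C1 untouched.

**Step 6**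
Reactants: 10 4-methoxybenzyl alcohol; 11 butyl vinyl ether
Product: 12 4-methoxybenzyl vinyl ether
Conditions: Pd(OCOCF3)2 (cat.), 4,7-diphenyl-1,10-phenanthroline, Et3N, 11 as solvent, 75 °C
Reagents that add atoms: none
Why: Pd(II)-catalysed transfer vinylation of a primary benzylic alcohol, driven by excess vinyl ether.

**Step 7**
Reactants: 12
Product: 14 (Z)-1-bromo-2-(4-methoxybenzyloxy)ethene, via dibromide 13 (not isolated)
Conditions: Br2, CH2Cl2, −78 °C; then i-Pr2NEt, −78 → 23 °C
Reagents that add atoms: bromine, BrBr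
Why: Bromine addition to the enol ether and dehydrobromination of the α-bromo ether; the cis (Z) 2-haloenol ether is the favoured isomer, as for the ethyl analogue.

**Step 8**
Reactants: 9; 14
Product: 16 (4aS,6S,7S,8aS)-6-[(Z)-2-(4-methoxybenzyloxy)ethenyl]-2,2-dimethyl-7-(prop-1-en-2-yl)hexahydro-4H-benzo[d][1,3]dioxin-6-ol, via vinyllithium 15 (not isolated)
Conditions: 14, t-BuLi (2 equiv), Et2O, −78 °C; CeCl3, THF, −78 °C; then 9, −78 °C
Reagents that add atoms: none
Why: Br/Li exchange with retention gives the O-chelated cis-β-alkoxyvinyllithium, which cannot undergo anti β-elimination; the organocerium adds without enolising the ketone. Attack anti to the isopropenyl group (equatorial; the axial path is blocked by the axial C15 methylene) sets C6 and gives the trans-dialkenyl carbinol.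

**Step 9**
Reactants: 16; 17 methyl bromoacetate
Product: 20 methyl 3β,15-isopropylidenedioxy-8β-(4-methoxybenzyloxy)-6-oxo-4αH,7αH-13-norgermacr-1(10)E-en-12-oate, via potassium alkoxide 18 (not isolated), via potassium enolate 19 (not isolated)
Conditions: KHMDS, THF, 0 → 45 °C; then 17, −78 → −20 °C
Reagents that add atoms: none
Why: Tandem anionic oxy-Cope rearrangement/enolate alkylation, the known ring expansion of trans-1,2-dialkenylcyclohexanol alkoxides to (E)-cyclodec-5-enone enolates with trapping in the same flask. Alkoxide 18 undergoes the [3,3] shift through a chair transition state in which both ring bonds (C5 on C6, C2 on C1) are equatorial; C1–C6 breaks and C8–C9 forms, so the ten-membered ring arises by ring expansion (6 → 10) and not by end-to-end closure. The equatorial C2 gives the (E)-C1=C10 olefin. C8 is set because the (Z)-enol ether places the PMB-oxy group axial on the chair whose sense is fixed by C1/C6 (S,S), and bond formation at C8 is suprafacial; this gives 8β-O (8R). The enolate 19 is formed only between C6 and C7. Its inner face is covered by the transannular C1=C10 unit, so the bromoacetate should enter at C7 on the outer face, anti to C9, which gives 7α-H. K+ bridging the enolate oxygen and the cis-disposed ether oxygen holds the conformer in which the C8–O bond lies near the enolate plane, where it cannot overlap for β-elimination. The selectivities needed are chair over boat (secured by the trans-diequatorial alkenyl groups), C- over O-alkylation (soft α-halo ester) and alkylation before ring-flip or elimination (cooling to −78 °C once the rearrangement is complete).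

**Step 10**
Reactants: 20
Product: 21 methyl 8β-hydroxy-3β,15-isopropylidenedioxy-6-oxo-4αH,7αH-13-norgermacr-1(10)E-en-12-oate
Conditions: DDQ, CH2Cl2/pH 7 buffer, 0 °C
Reagents that add atoms: none
Why: Oxidative cleavage of the PMB ether under buffered neutral conditions; the trisubstituted olefin, acetonide and ester are inert, and no base is present to trigger retro-aldol of the β-hydroxy ketone.

**Step 11**
Reactants: 21
Product: 23 8β-hydroxy-3β,15-isopropylidenedioxy-4αH-13-norgermacr-1(10)E-en-6α,12-olide, via diol ester 22 (not isolated)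
Conditions: Me4NBH(OAc)3, MeCN/AcOH, −30 °C; work-up; then PPTS (cat.), PhMe, 50 °C
Reagents that add atoms: none
Why: Evans–Saksena reduction; hydride is delivered intramolecularly from the C8–O–B species through a chair six-membered transition state, giving the 1,3-anti diol (6α-OH, 6R) whatever the ring conformation. Acid-catalysed closure onto O6 gives the trans-fused 6α,12-olide, the lactone isomer in which 8β-hydroxy germacranolides occur.

**Step 12**
Reactants: 23
Product: 26 8β-hydroxy-3β,15-isopropylidenedioxy-4αH-germacra-1(10)E,11(13)-dien-6α,12-olide, via Mannich base 24 (not isolated), via ammonium iodide 25 (not isolated)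
Conditions: LiHMDS (2.3 equiv), THF, −78 °C; Eschenmoser's salt, −78 → 0 °C; then MeI, MeOH, 23 °C; then aq. NaHCO3/CH2Cl2
Reagents that add atoms: N,N-dimethylmethyleneiminium iodide (Eschenmoser's salt), C=[N+](C)C.[I-]
Why: Standard α-methylenation of a γ-lactone (enolate Mannich reaction, quaternisation, elimination); the C8 alkoxide is a spectator, and the lactone carbonyl is masked as its enolate while the alkoxide is present.

**Step 13**
Reactants: 26; 27 angelic acid
Product: 29 8β-angeloyloxy-3β,15-isopropylidenedioxy-4αH-germacra-1(10)E,11(13)-dien-6α,12-olide, via mixed anhydride 28 (not isolated)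
Conditions: 27, 2,4,6-trichlorobenzoyl chloride, Et3N, PhMe, 23 °C; then 26, DMAP, PhMe, 23 °C
Reagents that add atoms: none
Why: Yamaguchi esterification; the hindered mixed anhydride acylates the secondary alcohol without Z → E isomerisation of the angeloyl unit.

**Step 14**
Reactants: 29
Product: 30 8β-angeloyloxy-3β,15-dihydroxy-4αH-germacra-1(10)E,11(13)-dien-6α,12-olide
Conditions: AcOH/THF/H2O (3:1:1), 40 °C
Reagents that add atoms: none
Why: Mild acid hydrolysis of a 1,3-dioxane acetonide; esters, methylene lactone and the olefin tolerate it.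

**Step 15**
Reactants: 30
Product: 31 8β-angeloyloxy-3β-hydroxy-15-(triethylsilyloxy)-4αH-germacra-1(10)E,11(13)-dien-6α,12-olide
Conditions: TESCl, imidazole, CH2Cl2, −78 °C
Reagents that add atoms: chlorotriethylsilane, CC[Si](Cl)(CC)CC
Why: Selective silylation of the primary over the secondary hydroxyl at low temperature.

**Step 16**
Reactants: 31
Product: 32 8β-angeloyloxy-3-oxo-15-(triethylsilyloxy)-4αH-germacra-1(10)E,11(13)-dien-6α,12-olide
Conditions: Dess–Martin periodinane, NaHCO3, CH2Cl2, 0 → 23 °C
Reagents that add atoms: none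
Why: Neutral buffered oxidation of the C3 carbinol; the relay stereocenter is erased, and neither C4 nor the β,γ-olefin should be disturbed.

**Step 17**
Reactants: 32
Product: 33 8β-angeloyloxy-15-hydroxy-3-oxo-4αH-germacra-1(10)E,11(13)-dien-6α,12-olide
Conditions: HF·pyridine, pyridine, THF, 0 °C
Reagents that add atoms: none
Why: Buffered fluoride cleavage of a primary TES ether; no free base is present that could cause retro-aldol or dehydration.

**Step 18**
Reactants: 33
Product: 34 argophyllone B
Conditions: dimethyldioxirane, acetone, −20 → 0 °C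
Reagents that add atoms: dimethyldioxirane, CC1(C)OO1
Why: Electrophilic epoxidation of the only electron-rich olefin (methylene lactone and angelate are electron-poor); attack on the exposed outer face of the (E)-cyclodecene should give the 1β,10α (1R,10R) epoxide, as peracids do with germacra-1(10)-enolides. The only by-product is acetone.

## Compound list

1 | 4,4-dimethoxycyclohexa-2,5-dien-1-one | COC1(OC)C=CC(=O)C=C1 | starting material
2 | potassium trifluoro(prop-1-en-2-yl)borate | [K+].CC(=C)[B-](F)(F)F | starting material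
3 | (S)-4,4-dimethoxy-5-(prop-1-en-2-yl)cyclohex-2-en-1-one | COC1(OC)C=CC(=O)C[C@H]1C(C)=C | intermediate
4 | (1S,5S)-4,4-dimethoxy-5-(prop-1-en-2-yl)cyclohex-2-en-1-ol | COC1(OC)C=C[C@@H](O)C[C@H]1C(C)=C | intermediate
5 | (bromomethyl)dimethylsilyl ether of 4 | COC1(OC)C=C[C@@H](O[Si](C)(C)CBr)C[C@H]1C(C)=C | intermediate
6 | cis-fused cyclic siloxane (C3–O–SiMe2–C15–C4) | COC1(OC)C[C@H]2C[Si](C)(C)O[C@H]2C[C@H]1C(C)=C | intermediate
7 | (1S,2S,5S)-2-(hydroxymethyl)-4,4-dimethoxy-5-(prop-1-en-2-yl)cyclohexan-1-ol | COC1(OC)C[C@@H](CO)[C@@H](O)C[C@H]1C(C)=C | intermediate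
8 | (4aS,7S,8aS)-6,6-dimethoxy-2,2-dimethyl-7-(prop-1-en-2-yl)hexahydro-4H-benzo[d][1,3]dioxine | CC1(C)OC[C@@H]2CC(OC)(OC)[C@H](C(C)=C)C[C@@H]2O1 | intermediate
9 | (4aS,7S,8aS)-2,2-dimethyl-7-(prop-1-en-2-yl)tetrahydro-4H-benzo[d][1,3]dioxin-6(5H)-one | CC1(C)OC[C@@H]2CC(=O)[C@H](C(C)=C)C[C@@H]2O1 | intermediate
10 | 4-methoxybenzyl alcohol | COc1ccc(CO)cc1 | starting material
11 | butyl vinyl ether | C=COCCCC | starting material
12 | 4-methoxybenzyl vinyl ether | COc1ccc(COC=C)cc1 | intermediate
13 | 1-(1,2-dibromoethoxymethyl)-4-methoxybenzene | COc1ccc(COC(Br)CBr)cc1 | intermediate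
14 | (Z)-1-bromo-2-(4-methoxybenzyloxy)ethene | COc1ccc(CO/C=C\Br)cc1 | intermediate
15 | (Z)-2-(4-methoxybenzyloxy)vinyllithium | COc1ccc(CO/C=C\[Li])cc1 | intermediate
16 | (4aS,6S,7S,8aS)-6-[(Z)-2-(4-methoxybenzyloxy)ethenyl]-2,2-dimethyl-7-(prop-1-en-2-yl)hexahydro-4H-benzo[d][1,3]dioxin-6-ol | CC1(C)OC[C@@H]2C[C@@](O)(/C=C\OCc3ccc(OC)cc3)[C@H](C(C)=C)C[C@@H]2O1 | intermediate
17 | methyl bromoacetate | COC(=O)CBr | starting material
18 | potassium alkoxide of 16 | [K+].CC1(C)OC[C@@H]2C[C@@]([O-])(/C=C\OCc3ccc(OC)cc3)[C@H](C(C)=C)C[C@@H]2O1 | intermediate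
19 | potassium C6–C7 enolate of the ten-membered ring (8β-OPMB, 1(10)E, 3β,15-acetonide) | [K+].[O-]/C1=C\[C@H](OCc2ccc(OC)cc2)C/C(C)=C/C[C@@H]3OC(C)(C)OC[C@@H]3C1 | intermediate
20 | methyl 3β,15-isopropylidenedioxy-8β-(4-methoxybenzyloxy)-6-oxo-4αH,7αH-13-norgermacr-1(10)E-en-12-oate | COC(=O)C[C@@H]1[C@H](OCc2ccc(OC)cc2)C/C(C)=C/C[C@@H]3OC(C)(C)OC[C@@H]3CC1=O | intermediate
21 | methyl 8β-hydroxy-3β,15-isopropylidenedioxy-6-oxo-4αH,7αH-13-norgermacr-1(10)E-en-12-oate | COC(=O)C[C@@H]1[C@H](O)C/C(C)=C/C[C@@H]3OC(C)(C)OC[C@@H]3CC1=O | intermediate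
22 | methyl 6α,8β-dihydroxy-3β,15-isopropylidenedioxy-4αH,7αH-13-norgermacr-1(10)E-en-12-oate | COC(=O)C[C@@H]1[C@H](O)C/C(C)=C/C[C@@H]2OC(C)(C)OC[C@@H]2C[C@H]1O | intermediate
23 | 8β-hydroxy-3β,15-isopropylidenedioxy-4αH-13-norgermacr-1(10)E-en-6α,12-olide | O=C1C[C@@H]2[C@H](O)C/C(C)=C/C[C@@H]3OC(C)(C)OC[C@@H]3C[C@H]2O1 | intermediate
24 | 13-(dimethylamino) Mannich base of 23 (C11 epimers) | CN(C)CC1C(=O)O[C@@H]2C[C@H]3COC(C)(C)O[C@H]3C/C=C(\C)C[C@@H](O)[C@@H]12 | intermediate
25 | trimethylammonium iodide of 24 | C[N+](C)(C)CC1C(=O)O[C@@H]2C[C@H]3COC(C)(C)O[C@H]3C/C=C(\C)C[C@@H](O)[C@@H]12.[I-] | intermediate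
26 | 8β-hydroxy-3β,15-isopropylidenedioxy-4αH-germacra-1(10)E,11(13)-dien-6α,12-olide | C=C1C(=O)O[C@@H]2C[C@H]3COC(C)(C)O[C@H]3C/C=C(\C)C[C@@H](O)[C@@H]12 | intermediate
27 | angelic acid, (Z)-2-methylbut-2-enoic acid | C/C=C(/C)C(=O)O | starting material
28 | angelic 2,4,6-trichlorobenzoic anhydride | C/C=C(/C)C(=O)OC(=O)c1c(Cl)cc(Cl)cc1Cl | intermediate
29 | 8β-angeloyloxy-3β,15-isopropylidenedioxy-4αH-germacra-1(10)E,11(13)-dien-6α,12-olide | C=C1C(=O)O[C@@H]2C[C@H]3COC(C)(C)O[C@H]3C/C=C(\C)C[C@@H](OC(=O)/C(C)=C\C)[C@@H]12 | intermediate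
30 | 8β-angeloyloxy-3β,15-dihydroxy-4αH-germacra-1(10)E,11(13)-dien-6α,12-olide | C=C1C(=O)O[C@@H]2C[C@@H](CO)[C@@H](O)C/C=C(\C)C[C@@H](OC(=O)/C(C)=C\C)[C@@H]12 | intermediate
31 | 8β-angeloyloxy-3β-hydroxy-15-(triethylsilyloxy)-4αH-germacra-1(10)E,11(13)-dien-6α,12-olide | C=C1C(=O)O[C@@H]2C[C@@H](CO[Si](CC)(CC)CC)[C@@H](O)C/C=C(\C)C[C@@H](OC(=O)/C(C)=C\C)[C@@H]12 | intermediate
32 | 8β-angeloyloxy-3-oxo-15-(triethylsilyloxy)-4αH-germacra-1(10)E,11(13)-dien-6α,12-olide | C=C1C(=O)O[C@@H]2C[C@@H](CO[Si](CC)(CC)CC)C(=O)C/C=C(\C)C[C@@H](OC(=O)/C(C)=C\C)[C@@H]12 | intermediate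
33 | 8β-angeloyloxy-15-hydroxy-3-oxo-4αH-germacra-1(10)E,11(13)-dien-6α,12-olide | C=C1C(=O)O[C@@H]2C[C@@H](CO)C(=O)C/C=C(\C)C[C@@H](OC(=O)/C(C)=C\C)[C@@H]12 | intermediate
34 | argophyllone B | C=C1C(=O)O[C@@H]2C[C@@H](CO)C(=O)C[C@H]3O[C@]3(C)C[C@@H](OC(=O)/C(C)=C\C)[C@@H]12 | target

## Step count and least certain steps

Total: 18 steps. Longest linear sequence: 16 steps (steps 1–5 and 8–18, from 1); steps 6–7 make the two-carbon partner 14.

**Step 9 (key step).** Three processes could defeat it: loss of the C8 alkoxide by β-elimination from the potassium enolate at the rearrangement temperature, leakage through a boat transition state (wrong C8), and alkylation after ring-flip of the enolate (wrong face at C7) or on oxygen. The fallback separates rearrangement from C–C bond formation and avoids a free enolate at C7. It sets out from 16: the rearrangement is quenched with chlorotrimethylsilane at −78 °C to give the trimethylsilyl enol ether F1. Copper-catalysed cyclopropanation of F1 with methyl diazoacetate on the same outer face gives the siloxycyclopropane ester F2. Fluoride-induced ring opening of this donor–acceptor cyclopropane gives the γ-keto ester and returns to the route at 20.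

**Step 11.** The diol ester could lactonise onto O8 (cis-fused 8,12-olide) instead of O6, or 21 could lactonise before the reduction and so lose the directing hydroxyl. The fallback keeps the PMB ether so that only O6 can lactonise, and corrects C6 by inversion. It sets out from 20: borohydride reduction, expected to come anti to C8, gives the 6β-alcohol, which closes to the cis-fused lactone F3. Saponification gives the hydroxy acid F4. Mitsunobu lactonisation inverts C6 to the trans-fused lactone PMB ether F5. DDQ cleavage of the PMB group returns to the route at 23.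

**Step 8.** The basic organometallic could enolise the α-isopropenyl ketone (epimerisation at C1, conjugation of the olefin), or the vinylmetal could decompose before it adds. The fallback uses a small, weakly basic acetylide and sets the (Z)-geometry afterwards. It sets out from 10 and 9: 10 and trichloroethylene with potassium hydride give (E)-1,2-dichlorovinyl 4-methoxybenzyl ether F6. Butyllithium converts it into lithium (4-methoxybenzyloxy)acetylide F7, which adds to 9 to give the alkynyl carbinol F8. Lindlar semi-hydrogenation of the ynol ether gives the (Z)-enol ether and returns to the route at 16.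

**Step 18.** Facial selectivity on the free hydroxy ketone could be poor if the macrocycle populates more than one conformer, and the primary alcohol could be over-oxidised by excess dioxirane. The fallback replaces substrate control by reagent control one stage earlier. It sets out from 31: Shi epoxidation with the fructose-derived ketone enantiomer matched to the (1R,10R) sense gives the epoxy alcohol F9. Dess–Martin oxidation gives the epoxy ketone silyl ether F10. Buffered HF·pyridine returns to the route at 34.

## Further compounds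

F1 | step 9 | trimethylsilyl enol ether of the ring-expanded ketone (C6–C7 enol ether, 8β-OPMB) | C[Si](C)(C)O/C1=C\[C@H](OCc2ccc(OC)cc2)C/C(C)=C/C[C@@H]3OC(C)(C)OC[C@@H]3C1
F2 | step 9 | methyl 6-(trimethylsilyloxy)-6,7-methano ester (siloxycyclopropane, C11 epimers) | COC(=O)C1[C@@H]2[C@H](OCc3ccc(OC)cc3)C/C(C)=C/C[C@@H]4OC(C)(C)OC[C@@H]4C[C@@]12O[Si](C)(C)C
F3 | step 11 | 3β,15-isopropylidenedioxy-8β-(4-methoxybenzyloxy)-4αH-13-norgermacr-1(10)E-en-6β,12-olide (cis-fused) | O=C1C[C@@H]2[C@H](OCc3ccc(OC)cc3)C/C(C)=C/C[C@@H]4OC(C)(C)OC[C@@H]4C[C@@H]2O1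
F4 | step 11 | 6β-hydroxy-3β,15-isopropylidenedioxy-8β-(4-methoxybenzyloxy)-4αH,7αH-13-norgermacr-1(10)E-en-12-oic acid | OC(=O)C[C@@H]1[C@H](OCc2ccc(OC)cc2)C/C(C)=C/C[C@@H]3OC(C)(C)OC[C@@H]3C[C@@H]1O
F5 | step 11 | 3β,15-isopropylidenedioxy-8β-(4-methoxybenzyloxy)-4αH-13-norgermacr-1(10)E-en-6α,12-olide (trans-fused) | O=C1C[C@@H]2[C@H](OCc3ccc(OC)cc3)C/C(C)=C/C[C@@H]4OC(C)(C)OC[C@@H]4C[C@H]2O1
F6 | step 8 | (E)-1,2-dichlorovinyl 4-methoxybenzyl ether | COc1ccc(CO/C(Cl)=C\Cl)cc1
F7 | step 8 | lithium (4-methoxybenzyloxy)acetylide | [Li]C#COCc1ccc(OC)cc1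
F8 | step 8 | (4aS,6S,7S,8aS)-6-[(4-methoxybenzyloxy)ethynyl]-2,2-dimethyl-7-(prop-1-en-2-yl)hexahydro-4H-benzo[d][1,3]dioxin-6-ol | CC1(C)OC[C@@H]2C[C@@](O)(C#COCc3ccc(OC)cc3)[C@H](C(C)=C)C[C@@H]2O1
F9 | step 18 | 8β-angeloyloxy-1β,10α-epoxy-3β-hydroxy-15-(triethylsilyloxy)-4αH-germacr-11(13)-en-6α,12-olide | C=C1C(=O)O[C@@H]2C[C@@H](CO[Si](CC)(CC)CC)[C@@H](O)C[C@H]3O[C@]3(C)C[C@@H](OC(=O)/C(C)=C\C)[C@@H]12
F10 | step 18 | 8β-angeloyloxy-1β,10α-epoxy-3-oxo-15-(triethylsilyloxy)-4αH-germacr-11(13)-en-6α,12-olide | C=C1C(=O)O[C@@H]2C[C@@H](CO[Si](CC)(CC)CC)C(=O)C[C@H]3O[C@]3(C)C[C@@H](OC(=O)/C(C)=C\C)[C@@H]12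
A1 | alternative 1 | open-chain aldehyde (Z)-2-(bromomethyl)enoate (C6 aldehyde, 3-OTES, 15-OTBS, 8-OPMB, 1(10)E) | COC(=O)/C(CBr)=C/[C@H](OCc1ccc(OC)cc1)C/C(C)=C/C[C@H](O[Si](CC)(CC)CC)[C@H](CO[Si](C)(C)C(C)(C)C)CC=O
A2 | alternative 1 | 8β-(4-methoxybenzyloxy)-3β-(triethylsilyloxy)-15-(tert-butyldimethylsilyloxy)-4αH-germacra-1(10)E,11(13)-dien-6α,12-olide | C=C1C(=O)O[C@@H]2C[C@@H](CO[Si](C)(C)C(C)(C)C)[C@@H](O[Si](CC)(CC)CC)C/C=C(\C)C[C@@H](OCc3ccc(OC)cc3)[C@@H]12
A3 | alternative 2 | 1,10-seco diene with the α-methylene lactone in place (terminal vinyl at C1, isopropenyl at C10) | C=C1C(=O)O[C@H](C[C@@H](CO[Si](C)(C)C(C)(C)C)[C@@H](O[Si](CC)(CC)CC)CC=C)[C@H]1[C@H](OCc2ccc(OC)cc2)CC(C)=C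
A4 | alternative 3 | trans-fused hydroazulene hydroxy tosylate (C6–C10 bond, C6–OH, C10–CH3, C1–OTs, 3β,15-acetonide) | CC1(C)OC[C@@H]2C[C@@]3(O)CCC[C@]3(C)[C@@H](OS(=O)(=O)c4ccc(C)cc4)C[C@@H]2O1
A5 | alternative 3 | 3β,15-isopropylidenedioxy-4αH-11,12,13-trinorgermacr-1(10)E-en-6-one | O=C1CCC/C(C)=C/C[C@@H]2OC(C)(C)OC[C@@H]2C1
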